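The constants used here stand for no real mixture; the rest is arithmetic.

I read each flask after 30 s, and the amount of target at that moment is the answer.

| flask | substrate | reagent | temperature | time |
|---|---|---|---|---|
| Friday's | 0.10 M | 1.00 equiv | 50 °C | 30 s |
| Monday's | 0.10 M | 1.00 equiv | 30 °C | 30 s |
| Sunday's | 0.10 M | 1.00 equiv | 10 °C | 30 s |

    substrate + reagent → intermediate A (k1 = 2.3 L mol⁻¹ s⁻¹, Ea1 = 65.0 kJ mol⁻¹)
    intermediate A ⇌ intermediate B (K2 = 1.4, k2 = 0.042 s⁻¹, Ea2 = 81.0 kJ mol⁻¹, ΔH2 = −53.0 kJ mol⁻¹)
    intermediate A ⇌ intermediate C (K3 = 0.14, k3 = 0.040 s⁻¹, Ea3 = 90.0 kJ mol⁻¹, ΔH3 = 1.00 kJ mol⁻¹)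
    intermediate A → target (k4 = 0.015 s⁻¹, Ea4 = 79.0 kJ mol⁻¹)
    reagent + intermediate B ⇌ intermediate D (K5 = 3.7 L mol⁻¹, k5 = 0.096 L mol⁻¹ s⁻¹, Ea5 = 46.0 kJ mol⁻¹, ΔH5 = −29.0 kJ mol⁻¹)
    intermediate C ⇌ intermediate E (K6 = 0.33, k6 = 0.044 s⁻¹, Ea6 = 86.0 kJ mol⁻¹, ΔH6 = −60.0 kJ mol⁻¹)
    target ⇌ isomer of the product (K7 = 0.14, k7 = 0.030 s⁻¹, Ea7 = 98.0 kJ mol⁻¹, ΔH7 = 38.0 kJ mol⁻¹)
    2 reagent → self-condensation product (k8 = 0.70 L mol⁻¹ s⁻¹, Ea8 = 62.0 kJ mol⁻¹)
    (constants at 50 °C)

- for a step with 2 of a species take k times the square, and two of it per event
- the constants hold at 50 °C; other temperatures follow from the activation energies and enthalpies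

* which flask leads in amount of target, in percent of the substrate charged ("all alike" within 1.5 percentage points) (Friday's / Monday's / Sunday's / all alike)
* how much target is there at the end, in percent of the substrate charged: Friday's
* how much target is there at the end, in percent of the substrate charged: Monday's
* how much target is there at the end, in percent of the substrate charged: Sunday's

Target forms from intermediate A in one step, at its rate constant times [intermediate A]. So, over a run, target plus the isomer made from it equals that constant times the time times the average [intermediate A]. At 50 °C the constant is 0.015 s⁻¹, which gives 0.450 for Friday's flask in 30 s. I call this product of the rate constant of intermediate A → target, at the flask's temperature, and the time the lifetime count. With the activation energy 79.0 kJ mol⁻¹, it comes to 0.0647 for Monday's flask and 0.00707 for Sunday's.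

Now I turn the question round: what must be true for Sunday's flask to beat Friday's? Sunday's ceiling is its count times a full charge, 0.707% of the substrate. So, leaving the isomer aside, Friday's flask must hold an average [intermediate A] below 1.57% of the charge. Self-condensation also uses reagent. At equal concentrations of substrate and reagent and at 50 °C, though, the step to intermediate A takes 62.2% of the reagent being used, and the activation energies 65.0 kJ mol⁻¹ and 62.0 kJ mol⁻¹ lie close together, so I hold that share roughly fixed as a working estimate.

With equal charges and no competition, the fraction of substrate converted is k[substrate]t/(1 + k[substrate]t), where k is the rate constant of the first step at the flask's temperature. That gives 87.3% for Friday's flask, which is more than the reagent share, so there I take the share as a rough figure for the conversion. It gives 58.3% for Monday's flask, a little below the share, and 18.5% for Sunday's. Intermediate A starts from nothing, so I take its average as half of each figure, a rough factor that I keep for Friday's flask too, although intermediate A drains there into intermediates B and C. Friday's average is then 31.1% of the charge, far above the 1.57% needed for the opposite outcome. My reckoning for target plus isomer is 14.0% for Friday's flask, 1.89% for Monday's and 0.0652% for Sunday's, so Friday's leads.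

The forecast names Friday's, with 13%, 1.6% and 0.06%, reasoning that “Cooling cuts both the formation of A”.

The simulation gives Friday's as the leader, with 12.4% of target, against 1.84% for Monday's and 0.0658% for Sunday's. Friday's target and its 1.50% of isomer, divided by the count, give an average intermediate A of 30.8%, and Sunday's target gives 9.30%, so between these flasks the count differs by a factor of 63.6 and the average by 3.31. The same recipe as Sunday's, run at 35 °C, has a count of 0.108, and its 3.36% of target and 0.128% of isomer give an average intermediate A of 32.3%, against 39.6% at the end.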